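The numbers in the tables are calculated on assumed constants, and the scatter is random.

I began from a one-step world: once the left-handed substrate had gone, I supposed, the right-handed substrate simply coupled to right-handed product, its logarithm falling in step with the dose, [free catalyst] times time (a pseudo-first-order decay).

in all of them: left-handed substrate 1.1 M; right-handed substrate 1.1 M; coupling partner 2.75 M; racemization catalyst 11 mM

| run | free catalyst | remark | time |
|---|---|---|---|
| teal | 1.1 mM | run made earlier |  |
| amber | 1.7 mM | run made earlier |  |
| flask | 2.2 mM |  | 25 h |

- teal (time / h: left-handed product / %, right-handed product / %, right-handed substrate / %): 1.33: 23, 0, 48; 4.00: 42, 5, 47; 8.00: 54, 1, 39; 10.0: 52, 4, 43; 15.0: 56, 6, 39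
- amber (time / h: left-handed product / %, right-handed product / %, right-handed substrate / %): 3.00: 48, 2, 45; 6.00: 53, 2, 43; 10.0: 54, 5, 40; 12.0: 55, 9, 38; 15.0: 55, 8, 38

(scatter of a reading: 1.5 percentage points)

* concentration of left-handed product at 25 h, in M
* concentration of right-handed product at 25 h, in M
* concentration of right-handed substrate at 25 h, in M
* concentration of coupling partner at 25 h, in M

- free catalyst is single-handed; left-handed substrate and right-handed substrate are mirror images of each other, charged as a racemate, each of them at the stated concentration

In the amber run at 15.0 h the three readings summed to 101%, so I set the left-handed substrate aside. I called ln(([right-handed substrate] + [right-handed product]) / [right-handed substrate]) the leak exponent, and the amber run read 0.191. The teal run read 0.143 at 0.647 of that dose, roughly in step. The flask took 2.16 times the amber dose, so its leak exponent at 25 h should be 0.412.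

From below, the flask's larger dose should give it the amber run's right-handed product, 0.176 M. From above, growth proportional to dose with no running down gave 0.380 M. Applying the exponent to the amber pool of 46.0% tightened this to 0.342 M of right-handed product and 0.670 M of right-handed substrate. With left-handed product held at 1.21 M and one coupling partner per product, [coupling partner] came to 1.20 M.

The forecast gave 1.23 M, 0.32 M, 0.65 M and 1.2 M in the asked order, its right-handed product inside my bracket, reasoning of that product's growth “so it is roughly proportional to catalyst”.

The flask gave 1.23 M, 0.285 M, 0.689 M and 1.24 M.

    coupling partner + free catalyst + right-handed substrate → free catalyst + right-handed product (k = 0.00119 M⁻² s⁻¹)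
    coupling partner + free catalyst + left-handed substrate → free catalyst + left-handed product (k = 0.0579 M⁻² s⁻¹)
    racemization catalyst → spent catalyst (k = 8.03 × 10⁻⁵ s⁻¹)
    left-handed substrate + racemization catalyst ⇌ right-handed substrate + racemization catalyst, rate k4*[racemization catalyst]*[left-handed substrate] forward; the back reaction follows from the equilibrium constant (k = 0.00126 M⁻¹ s⁻¹)

The flask's leak exponent came to 0.347, below my 0.412. A neighbouring flask, charged with 8.80 mM of free catalyst, took 4.00 times the flask's dose, so the same scaling gave an exponent of 1.39 and 0.243 M of right-handed substrate. The neighbouring flask held 0.324 M of right-handed substrate beside 0.642 M of right-handed product, an exponent of 1.09, smaller than scaled. The neighbouring flask's coupling partner stood at 0.874 M, against 1.24 M in the flask.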